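**Strategy.** The whole skeleton is traced back to the sp–sp bond of 1,4-diethoxybuta-1,3-diyne, which becomes the crowded B–C biaryl bond. In one thermal operation a double Danheiser-type benzannulation with two molecules of racemic 3-ethoxy-4-(2,4,6-trimethoxyphenyl)cyclobutenone should grow rings B and C around that bond, rings A and D being already attached. This exploits the twofold symmetry (chlorine aside) about the bond joining C5 of ring B to C5 of ring C: numbering each inner ring from the carbon bonded to its terminal ring (C1), the hydroxyl carbon C6 lies between C1 and C5, and C3, para to C6, carries H in ring B and Cl in ring C. Chlorine enters late, after the inner rings are differentiated.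

Key step: step 4

Ring labels: ring A is the terminal ring on the chlorine-free inner ring B; ring C is the chlorinated inner ring and ring D its terminal ring.

Assumption: the target carries no descriptor for the tetra-ortho-oxygenated B–C axis, so it is treated as stereochemically undefined and every biaryl is made as the racemate about that axis.

Step 1
Reactants: 1 ethoxyacetylene (two molecules)
Product: 2 1,4-diethoxybuta-1,3-diyne
Conditions: CuCl (10 mol %), TMEDA (20 mol %), O2 (1 atm), 4 Å MS, acetone, 0 °C → rt; filter through neutral alumina, keep as a cold solution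
Reagents that add atoms: none
Why: Glaser–Hay oxidative homocoupling of a terminal alkyne through copper acetylides (CuCl·TMEDA turned over by O2) joins the two sp carbons remote from oxygen, and the basic, acid-free medium with sieves should protect the acid-labile ynol ether from hydration.

Step 2
Reactants: 3 (2,4,6-trimethoxyphenyl)acetic acid
Product: 4 (2,4,6-trimethoxyphenyl)acetyl chloride
Conditions: (COCl)2 (1.5 equiv), CH2Cl2, 0 °C → rt, no DMF; evaporate, use crude
Reagents that add atoms: oxalyl chloride, O=C(Cl)C(Cl)=O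
Why: Acid chloride formation with oxalyl chloride is routine, and DMF is left out so that no Vilsmeier reagent can formylate the very electron-rich trimethoxyphenyl ring.

Step 3
Reactants: 4 (2,4,6-trimethoxyphenyl)acetyl chloride; 1 ethoxyacetylene
Product: 6 3-ethoxy-4-(2,4,6-trimethoxyphenyl)cyclobut-2-en-1-one (racemic), via arylketene 5 (not isolated)
Conditions: 1 (3 equiv), Et3N (1.2 equiv, slow addition), Et2O, 0 °C → rt; neutral work-up
Reagents that add atoms: none
Why: Dehydrochlorination of 4 by Et3N gives arylketene 5, which should undergo the known regioselective ketene–ynol ether [2+2] cycloaddition with excess ethoxyacetylene (ketene carbonyl carbon to the unsubstituted alkyne carbon), the two ortho methoxy groups slowing ketene dimerization; the C4 stereocentre forms without control (racemic) and is destroyed in step 4.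

Step 4
Reactants: 2 1,4-diethoxybuta-1,3-diyne; 6 3-ethoxy-4-(2,4,6-trimethoxyphenyl)cyclobut-2-en-1-one (racemic, two molecules)
Product: 11 4,4',6,6'-tetraethoxy-3,3'-bis(2,4,6-trimethoxyphenyl)biphenyl-2,2'-diol, via vinylketene 7 (not isolated), via vinylcyclobutenone 8 (not isolated), via dienylketene 9 (not isolated), via alkynylphenol 10 (not isolated)
Conditions: 2 (1.0 equiv), 6 (2.4 equiv), PhMe (0.3 M), Ar, sealed tube, 80 °C then 100–110 °C; then K2CO3, MeOH, rt (cleaves any O-acylated phenol)
Reagents that add atoms: none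
Why: Proposed new method: heating should open each molecule of 6 by 4π electrocyclic cleavage of its C1–C4 bond to vinylketene 7, whose electrophilic carbonyl carbon adds to the nucleophilic inner carbon of one ynol ether of 2 in a [2+2] cycloaddition to give 8; 4π opening of 8 to dienylketene 9, thermal 6π electrocyclization and tautomerization then give phenol 10, and the same sequence on the remaining aryl-substituted ynol ether of 10 gives 11. The closest known reaction type is the Danheiser benzannulation of one cyclobutenone with one alkoxy- or siloxyalkyne to a resorcinol monoether; its use on both triple bonds of a conjugated dialkoxydiyne, and with a 3-alkoxy-4-arylcyclobutenone, has not been shown. Ring B and ring C are each closed by disrotatory 6π electrocyclization of a dienylketene (bond between the former cyclobutenone C1 and C4), after the [2+2] step has made the two new skeletal bonds of that ring. No stereocentre is created, the C4 centre of 6 is erased, and the B–C axis arises racemic. The step needs ynol-ether polarization (oxygen lone pair making the inner alkyne carbon nucleophilic) to fix the regiochemistry, so that each new hydroxyl lands beside the B–C bond and the oxygens alternate; it also needs the vinylketene not to close onto its own aryl ring, which the two ortho methoxy groups prevent because that closure could not aromatize.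

Step 5
Reactants: 11 4,4',6,6'-tetraethoxy-3,3'-bis(2,4,6-trimethoxyphenyl)biphenyl-2,2'-diol
Product: 12 4,4',6,6'-tetraethoxy-2'-methoxy-3,3'-bis(2,4,6-trimethoxyphenyl)biphenyl-2-ol
Conditions: KOtBu (1.0 equiv), DMF, 0 °C; MeI (3 equiv), 0 °C → rt
Reagents that add atoms: iodomethane, CI
Why: Williamson O-methylation under stoichiometric base control: a 2,2'-biphenol ionizes far more easily the first time than the second (hydrogen-bonded monoanion), so one equivalent of base should give only the monophenoxide, and the neutral monoether 12 cannot be methylated again.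

Step 6
Reactants: 12 4,4',6,6'-tetraethoxy-2'-methoxy-3,3'-bis(2,4,6-trimethoxyphenyl)biphenyl-2-ol
Product: 13 5-chloro-4,4',6,6'-tetraethoxy-2'-methoxy-3,3'-bis(2,4,6-trimethoxyphenyl)biphenyl-2-ol
Conditions: NaH (1.05 equiv), THF, 0 °C; NCS (1.0 equiv), −40 → 0 °C; then 0.5 M HCl
Reagents that add atoms: N-chlorosuccinimide, O=C1CCC(=O)N1Cl
Why: Electrophilic aromatic chlorination of a phenoxide with NCS: only the future ring C carries a free OH, its phenoxide is far more nucleophilic than the neutral alkoxy-substituted rings A, B and D, and both ortho positions are blocked, so chlorine should enter only at the para C–H between the two ethoxy groups.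

Step 7
Reactants: 13 5-chloro-4,4',6,6'-tetraethoxy-2'-methoxy-3,3'-bis(2,4,6-trimethoxyphenyl)biphenyl-2-ol
Product: 14 5'-chloro-1,1':3',1'':3'',1'''-quaterphenyl-2,2',2'',2''',4,4',4'',4''',6,6',6'',6'''-dodecol (CNP0271703.0)
Conditions: BBr3 (ca. 25 equiv), CH2Cl2, −78 °C → rt → 40 °C, Ar; then degassed ice/H2O; C18 or Sephadex LH-20 under Ar
Reagents that add atoms: none
Why: Lewis acid ether cleavage with BBr3 (O–B coordination, bromide attack at the alkyl carbon) should remove all seven methyl and four ethyl groups while leaving the aryl C–Cl bond and the three biaryl bonds untouched.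

**Compound list**

1 | ethoxyacetylene (ethoxyethyne) | C#COCC | starting material
2 | 1,4-diethoxybuta-1,3-diyne | CCOC#CC#COCC | intermediate
3 | (2,4,6-trimethoxyphenyl)acetic acid | COc1cc(OC)c(CC(=O)O)c(OC)c1 | starting material
4 | (2,4,6-trimethoxyphenyl)acetyl chloride | COc1cc(OC)c(CC(=O)Cl)c(OC)c1 | intermediate
5 | (2,4,6-trimethoxyphenyl)ketene, 2-(2,4,6-trimethoxyphenyl)ethen-1-one | COc1cc(OC)c(C=C=O)c(OC)c1 | intermediate (not isolated)
6 | 3-ethoxy-4-(2,4,6-trimethoxyphenyl)cyclobut-2-en-1-one, racemic at C4 | CCOC1=CC(=O)C1c1c(OC)cc(OC)cc1OC | intermediate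
7 | (Z)-3-ethoxy-4-(2,4,6-trimethoxyphenyl)buta-1,3-dien-1-one (aryl rotated outward; geometry is lost on ring closure) | O=C=C/C(OCC)=C/c1c(OC)cc(OC)cc1OC | intermediate (not isolated)
8 | 3-ethoxy-2-(ethoxyethynyl)-4-[(Z)-1-ethoxy-2-(2,4,6-trimethoxyphenyl)ethenyl]cyclobut-2-en-1-one, racemic | O=C1C(C#COCC)=C(OCC)C1/C(OCC)=C/c1c(OC)cc(OC)cc1OC | intermediate (not isolated)
9 | (3E,5Z)-3,5-diethoxy-2-(ethoxyethynyl)-6-(2,4,6-trimethoxyphenyl)hexa-1,3,5-trien-1-one | O=C=C(C#COCC)/C(OCC)=C\C(OCC)=C\c1c(OC)cc(OC)cc1OC | intermediate (not isolated)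
10 | 3,5-diethoxy-2-(ethoxyethynyl)-6-(2,4,6-trimethoxyphenyl)phenol | CCOC#Cc1c(OCC)cc(OCC)c(-c2c(OC)cc(OC)cc2OC)c1O | intermediate (not isolated)
11 | 4,4',6,6'-tetraethoxy-3,3'-bis(2,4,6-trimethoxyphenyl)biphenyl-2,2'-diol (racemic about the axis) | CCOc1cc(OCC)c(-c2c(OC)cc(OC)cc2OC)c(O)c1-c1c(OCC)cc(OCC)c(-c2c(OC)cc(OC)cc2OC)c1O | intermediate
12 | 4,4',6,6'-tetraethoxy-2'-methoxy-3,3'-bis(2,4,6-trimethoxyphenyl)biphenyl-2-ol (racemic about the axis) | CCOc1cc(OCC)c(-c2c(OC)cc(OC)cc2OC)c(OC)c1-c1c(OCC)cc(OCC)c(-c2c(OC)cc(OC)cc2OC)c1O | intermediate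
13 | 5-chloro-4,4',6,6'-tetraethoxy-2'-methoxy-3,3'-bis(2,4,6-trimethoxyphenyl)biphenyl-2-ol (racemic about the axis) | CCOc1cc(OCC)c(-c2c(OC)cc(OC)cc2OC)c(OC)c1-c1c(OCC)c(Cl)c(OCC)c(-c2c(OC)cc(OC)cc2OC)c1O | intermediate
14 | 5'-chloro-1,1':3',1'':3'',1'''-quaterphenyl-2,2',2'',2''',4,4',4'',4''',6,6',6'',6'''-dodecol (CNP0271703.0) | Oc1cc(O)c(-c2c(O)cc(O)c(-c3c(O)c(Cl)c(O)c(-c4c(O)cc(O)cc4O)c3O)c2O)c(O)c1 | target

**Totals.** Total step count: 7. Longest linear sequence: 6 steps (steps 2–7 from acid 3; the diyne branch is step 1).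

**Steps most likely to fail**

1. Step 4 (new method). The ethoxyalkyne termini may lose ethylene by retro-ene fragmentation at the annulation temperature, and the vinylketene may oligomerize. The cascade may also stall after the first annulation, through acylation of the new phenol or its addition across the neighbouring ynol ether, or through crowding in the second [2+2] step. The fallback uses known chemistry only, sets out from 6 (with 1) and returns at 11. A single Danheiser benzannulation of 6 with excess ethoxyacetylene (PhMe, 80 °C) should give 3,5-diethoxy-2-(2,4,6-trimethoxyphenyl)phenol F1. Protection with MOMCl and iPr2NEt gives 1,5-diethoxy-3-(methoxymethoxy)-2-(2,4,6-trimethoxyphenyl)benzene F2. Directed ortho-lithiation with n-BuLi in THF at 0 °C, at the C–H between the MOM ether and the ethoxy group, gives 2,4-diethoxy-6-(methoxymethoxy)-5-(2,4,6-trimethoxyphenyl)phenyllithium F3. Quenching with I2 gives 1,5-diethoxy-2-iodo-3-(methoxymethoxy)-4-(2,4,6-trimethoxyphenyl)benzene F4. Ullmann homocoupling (Cu powder, DMF, heat) then forms the B–C bond in 4,4',6,6'-tetraethoxy-2,2'-bis(methoxymethoxy)-3,3'-bis(2,4,6-trimethoxyphenyl)biphenyl F5. HCl in MeOH removes both MOM groups to give 11.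

2. Step 7. Cleavage of the four ethyl ethers may stop short, and the dodecaphenol may be lost to air oxidation and adsorption during isolation. The fallback sets out from 13 and returns at 14 by trap and release. The crude product of exhaustive dealkylation (BBr3, or molten pyridinium chloride for stubborn ethyl ethers) is acetylated at once with Ac2O, pyridine and DMAP to 5'-chloro-1,1':3',1'':3'',1'''-quaterphenyl-2,2',2'',2''',4,4',4'',4''',6,6',6'',6'''-dodecayl dodecaacetate F6. F6 is stable on silica and can be separated from partly dealkylated material. Degassed HCl in MeOH then releases 14.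

3. Step 5. O-alkylation of the doubly flanked, hydrogen-bonded phenoxide may be sluggish, or methylation may go to the para carbon instead. The fallback sets out from 11 and returns at 14 without the protecting step. The monoanion of 11 (NaH, 1.0 equiv, THF) is chlorinated with a slight deficit of NCS at low temperature to 5-chloro-4,4',6,6'-tetraethoxy-3,3'-bis(2,4,6-trimethoxyphenyl)biphenyl-2,2'-diol F7. F7 is separated from recovered 11 (recycled) and from dichlorinated material. BBr3 as in step 7 then gives 14.

**Further compounds**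

F1 | step 4 | 3,5-diethoxy-2-(2,4,6-trimethoxyphenyl)phenol | CCOc1cc(O)c(-c2c(OC)cc(OC)cc2OC)c(OCC)c1
F2 | step 4 | 1,5-diethoxy-3-(methoxymethoxy)-2-(2,4,6-trimethoxyphenyl)benzene | CCOc1cc(OCOC)c(-c2c(OC)cc(OC)cc2OC)c(OCC)c1
F3 | step 4 | 2,4-diethoxy-6-(methoxymethoxy)-5-(2,4,6-trimethoxyphenyl)phenyllithium | CCOc1cc(OCC)c(-c2c(OC)cc(OC)cc2OC)c(OCOC)c1[Li]
F4 | step 4 | 1,5-diethoxy-2-iodo-3-(methoxymethoxy)-4-(2,4,6-trimethoxyphenyl)benzene | CCOc1cc(OCC)c(-c2c(OC)cc(OC)cc2OC)c(OCOC)c1I
F5 | step 4 | 4,4',6,6'-tetraethoxy-2,2'-bis(methoxymethoxy)-3,3'-bis(2,4,6-trimethoxyphenyl)biphenyl | CCOc1cc(OCC)c(-c2c(OC)cc(OC)cc2OC)c(OCOC)c1-c1c(OCC)cc(OCC)c(-c2c(OC)cc(OC)cc2OC)c1OCOC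
F6 | step 7 | 5'-chloro-1,1':3',1'':3'',1'''-quaterphenyl-2,2',2'',2''',4,4',4'',4''',6,6',6'',6'''-dodecayl dodecaacetate | CC(=O)Oc1cc(OC(C)=O)c(-c2c(OC(C)=O)cc(OC(C)=O)c(-c3c(OC(C)=O)c(Cl)c(OC(C)=O)c(-c4c(OC(C)=O)cc(OC(C)=O)cc4OC(C)=O)c3OC(C)=O)c2OC(C)=O)c(OC(C)=O)c1
F7 | step 5 | 5-chloro-4,4',6,6'-tetraethoxy-3,3'-bis(2,4,6-trimethoxyphenyl)biphenyl-2,2'-diol | CCOc1cc(OCC)c(-c2c(OC)cc(OC)cc2OC)c(O)c1-c1c(OCC)c(Cl)c(OCC)c(-c2c(OC)cc(OC)cc2OC)c1O
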